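**Retrosynthetic overview**
1. Enabling feature: the quaternary C3a (allyl, C3) of the cyclohexadienone ring is bonded to C7a, which is at ketone level (O1–C7a=C7–C6=O is a vinylogous ester). C3a/C7a is therefore a retro-semipinacol pair, and C2–O1 is a γ-hydroxy group for that ketone.
2. Key disconnection: C3–C3a by a 1,2-shift of C3 from the carbinol carbon of a p-quinol (C7a–OH) to the allyl-bearing dienone β-carbon, and O1–C7a by cyclodehydration of O1 onto the C7a ketone so formed, both in one pot from quinol benzoate 8.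
3. 8 comes from the aromatic 1,2-diarylpropyl benzoate 6 by oxidative dearomatisation of the veratrole ring, the benzoate C=O delivering oxygen to C7a. 6 comes from ketone 3 and bromide 2 by Pd α-arylation, DKR hydrogenation and Mitsunobu inversion, which sets the 2,3-cis pair.
4. Ring order: both benzene rings are bought; the cyclohexadienone is unveiled from one of them in step 5, the dihydrofuran ring closes last (step 6), and O-methylation ends the route.

Key step: step 6

Remark (assumption): 1 and 3 are taken as commercial. The CIP descriptor of the methyl-bearing carbon switches between S and R along the route only because substituent priorities change; that atom is never inverted.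

Step 1
Reactants: 1 methyl eugenol (4-allyl-1,2-dimethoxybenzene)
Product: 2 1-allyl-2-bromo-4,5-dimethoxybenzene
Conditions: NBS (1.05 equiv), MeCN, 0 °C → rt, dark
Reagents that add atoms: N-bromosuccinimide, O=C1CCC(=O)N1Br
Why: Electrophilic aromatic bromination of the veratrole ring should occur para to a methoxy group and ortho to the allyl chain, and NBS in MeCN brominates the activated arene faster than the isolated terminal alkene.

Step 2
Reactants: 2 1-allyl-2-bromo-4,5-dimethoxybenzene; 3 1-(3,4,5-trimethoxyphenyl)propan-1-one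
Product: 4 rac-2-(2-allyl-4,5-dimethoxyphenyl)-1-(3,4,5-trimethoxyphenyl)propan-1-one
Conditions: Pd2(dba)3 (1 mol %), XPhos (2.5 mol %), NaOt-Bu (1.3 equiv), toluene, 70 °C
Reagents that add atoms: none
Why: Buchwald–Hartwig-type Pd-catalysed α-arylation of the ketone enolate should stop at mono-arylation because the product α-carbon is tertiary and hindered; the stereocentre is formed racemic on purpose.

Step 3
Reactants: 4 rac-2-(2-allyl-4,5-dimethoxyphenyl)-1-(3,4,5-trimethoxyphenyl)propan-1-one
Product: 5 (1S,2S)-2-(2-allyl-4,5-dimethoxyphenyl)-1-(3,4,5-trimethoxyphenyl)propan-1-ol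
Conditions: RuCl2[(R)-xylBINAP][(R)-DAIPEN] (0.5 mol %), t-BuOK (5 mol %), H2 (10 atm), i-PrOH, 25 °C
Reagents that add atoms: none
Why: Noyori asymmetric hydrogenation with dynamic kinetic resolution: the α-aryl stereocentre epimerises through the enolate faster than the C=O is reduced, the catalyst (antipode chosen by analogy with α-aryl propiophenones) fixes the carbinol as S, matched Felkin-type hydride delivery fixes C2 relative to it, and the Ru–diamine catalyst leaves the C=C bond alone.

Step 4
Reactants: 5 (1S,2S)-2-(2-allyl-4,5-dimethoxyphenyl)-1-(3,4,5-trimethoxyphenyl)propan-1-ol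
Product: 6 (1R,2S)-2-(2-allyl-4,5-dimethoxyphenyl)-1-(3,4,5-trimethoxyphenyl)propyl benzoate
Conditions: PPh3, DIAD, PhCO2H, toluene, 0 °C → rt
Reagents that add atoms: benzoic acid, O=C(O)c1ccccc1
Why: Mitsunobu reaction: SN2 displacement of the alkoxyphosphonium by benzoate inverts the carbinol carbon to the 1R,2S arrangement that becomes the 2,3-cis pair of the target, and the benzoate installed is the internal oxygen donor of step 5.

Step 5
Reactants: 6 (1R,2S)-2-(2-allyl-4,5-dimethoxyphenyl)-1-(3,4,5-trimethoxyphenyl)propyl benzoate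
Product: 8 (1R,2R)-2-[(1S)-2-allyl-1-hydroxy-5-methoxy-4-oxocyclohexa-2,5-dien-1-yl]-1-(3,4,5-trimethoxyphenyl)propyl benzoate, via spiro hemi-orthoester 7 (not isolated)
Conditions: PhI(OCOCF3)2 (1.2 equiv), (CF3)2CHOH/CH2Cl2, −20 °C; then aq. NaHCO3/MeCN, 0 °C
Reagents that add atoms: water, O
Why: Proposed new method: two-electron oxidation of the more electron-rich veratrole ring by iodine(III) in HFIP should place a cation on the alkyl-bearing carbon para to OMe, which the benzoate C=O traps as a spiro 1,3-dioxan-2-ylium ion (neighbouring acyloxy participation, as in the Woodward–Prévost reaction and iodocarbonate cyclisation); A(1,3) strain holds the benzylic C–H in the ring plane toward the allyl group (which also disfavours benzylic deprotonation), so oxygen arrives on the face carrying the carbinol carbon and sets the quinol carbon as S; buffered hydrolysis should collapse hemi-orthoester 7 by expelling the less basic tertiary quinol oxygen (secondary benzoate kept) and turn the para O-methyl oxocarbenium into the dienone C=O; the closest known reactions are iodine(III)-mediated ipso-spirocyclisations of p-substituted phenol ethers with internal carboxylic acid or amide nucleophiles.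

Step 6
Reactants: 8 (1R,2R)-2-[(1S)-2-allyl-1-hydroxy-5-methoxy-4-oxocyclohexa-2,5-dien-1-yl]-1-(3,4,5-trimethoxyphenyl)propyl benzoate
Product: 11 (2R,3S,3aS)-3a-allyl-5-hydroxy-3-methyl-2-(3,4,5-trimethoxyphenyl)-3,3a-dihydro-1-benzofuran-6(2H)-one, via enedione benzoate 9 (not isolated), via hydroxy enedione 10 (not isolated)
Conditions: BF3·OEt2 (0.3 equiv), CH2Cl2, −40 → 0 °C; then NaOMe (cat.), MeOH, 0 °C → rt; then PPTS to pH ≈ 4, rt
Reagents that add atoms: none
Why: Proposed new method: BF3 activates the dienone C=O so that positive charge develops at the allyl-bearing β-carbon (C3a), and C3, whose bond to the carbinol carbon C7a is parallel to the empty p-orbital and is pushed by the C7a–OH lone pair, shifts suprafacially to C3a to give enedione 9; this is a vinylogous semipinacol/α-ketol shift of a p-quinol, the closest known types being the acid-catalysed quinol 1,2-shifts (dienone–phenol, quinol–enedione). Methoxide then removes the benzoate, and under PPTS the freed O1 adds to the C7a ketone (5-exo-trig) to a hemiketal that loses water while the C6 methyl enol ether is cleaved to the C6 ketone (vinylogous-ester transposition), and the resulting 1,2-dione enolises to diosphenol 11. C3 migrates with retention, C3a is set by the suprafacial shift and so copies the configuration of C7a in 8 (1,2-chirality transfer), and C2 is not touched. The step needs migration to C3a and not to C7 (which would aromatise): C3a is the tertiary, more cationic terminus, whereas C7 is the β-carbon of the methoxy enol ether, the same terminus preference that nucleophiles show toward related 2-allyl-5-methoxy quinone-ketal cations. It also needs O1 to stay out of the dienone (oxa-Michael addition) until the shift is over, which the benzoate ensures.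

Step 7
Reactants: 11 (2R,3S,3aS)-3a-allyl-5-hydroxy-3-methyl-2-(3,4,5-trimethoxyphenyl)-3,3a-dihydro-1-benzofuran-6(2H)-one
Product: 12 (2R,3S,3aS)-3a-allyl-5-methoxy-3-methyl-2-(3,4,5-trimethoxyphenyl)-3,3a-dihydro-1-benzofuran-6(2H)-one
Conditions: MeI (2 equiv), K2CO3 (1.5 equiv), acetone, rt
Reagents that add atoms: iodomethane, CI
Why: Williamson-type O-methylation of the acidic diosphenol OH should favour O- over C-alkylation of the cross-conjugated enolate and touches no stereocentre.

**Compound list**
1 | methyl eugenol (4-allyl-1,2-dimethoxybenzene) | C=CCc1ccc(OC)c(OC)c1 | starting material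
2 | 1-allyl-2-bromo-4,5-dimethoxybenzene | C=CCc1cc(OC)c(OC)cc1Br | intermediate
3 | 1-(3,4,5-trimethoxyphenyl)propan-1-one | CCC(=O)c1cc(OC)c(OC)c(OC)c1 | starting material
4 | rac-2-(2-allyl-4,5-dimethoxyphenyl)-1-(3,4,5-trimethoxyphenyl)propan-1-one | CC(C(=O)c1cc(OC)c(OC)c(OC)c1)c1cc(OC)c(OC)cc1CC=C | intermediate
5 | (1S,2S)-2-(2-allyl-4,5-dimethoxyphenyl)-1-(3,4,5-trimethoxyphenyl)propan-1-ol | C[C@@H](c1cc(OC)c(OC)cc1CC=C)[C@H](O)c1cc(OC)c(OC)c(OC)c1 | intermediate
6 | (1R,2S)-2-(2-allyl-4,5-dimethoxyphenyl)-1-(3,4,5-trimethoxyphenyl)propyl benzoate | C[C@@H](c1cc(OC)c(OC)cc1CC=C)[C@@H](OC(=O)c1ccccc1)c1cc(OC)c(OC)c(OC)c1 | intermediate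
7 | spiro hemi-orthoester (2-hydroxy-2-phenyl-1,3-dioxane spiro-fused at the quinol carbon; orthoester carbon unspecified; not isolated) | O=C1C=C(CC=C)[C@@]2(OC(O)(c3ccccc3)O[C@@H](c3cc(OC)c(OC)c(OC)c3)[C@H]2C)C=C1OC | intermediate
8 | (1R,2R)-2-[(1S)-2-allyl-1-hydroxy-5-methoxy-4-oxocyclohexa-2,5-dien-1-yl]-1-(3,4,5-trimethoxyphenyl)propyl benzoate | O=C1C=C(CC=C)[C@](O)([C@H](C)[C@@H](OC(=O)c2ccccc2)c2cc(OC)c(OC)c(OC)c2)C=C1OC | intermediate
9 | enedione benzoate: (1R,2S)-2-[(1R)-1-allyl-4-methoxy-2,5-dioxocyclohex-3-en-1-yl]-1-(3,4,5-trimethoxyphenyl)propyl benzoate (not isolated) | C=CC[C@@]1(CC(=O)C(OC)=CC1=O)[C@H](C)[C@@H](OC(=O)c1ccccc1)c1cc(OC)c(OC)c(OC)c1 | intermediate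
10 | hydroxy enedione: (5R)-5-allyl-5-[(1R,2S)-1-hydroxy-1-(3,4,5-trimethoxyphenyl)propan-2-yl]-2-methoxycyclohex-2-ene-1,4-dione (not isolated) | C=CC[C@@]1(CC(=O)C(OC)=CC1=O)[C@H](C)[C@@H](O)c1cc(OC)c(OC)c(OC)c1 | intermediate
11 | (2R,3S,3aS)-3a-allyl-5-hydroxy-3-methyl-2-(3,4,5-trimethoxyphenyl)-3,3a-dihydro-1-benzofuran-6(2H)-one | C=CC[C@]12C=C(O)C(=O)C=C1O[C@@H](c1cc(OC)c(OC)c(OC)c1)[C@H]2C | intermediate
12 | (2R,3S,3aS)-3a-allyl-5-methoxy-3-methyl-2-(3,4,5-trimethoxyphenyl)-3,3a-dihydro-1-benzofuran-6(2H)-one | C=CC[C@]12C=C(OC)C(=O)C=C1O[C@@H](c1cc(OC)c(OC)c(OC)c1)[C@H]2C | target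

**Step count and risks**
Total steps: 7. Longest linear sequence: 7 (1 → 12; 3 enters at step 2).

Steps most likely to fail:

1. Step 6 (Proposed new method). What may go wrong: the side chain migrates to the unsubstituted terminus C7 and the ring aromatises; the benzoate is lost before the shift so that O1 adds to the dienone; or the closed 2,3-cis ring epimerises at the benzylic C2 under acid. Fallback (known chemistry, sets out from 2 and 3, comes back at 12): the bicyclic core is built instead by the acid-catalysed annulation of a quinone monoketal with an (E)-propenylarene. Ketone 3 is reduced (NaBH4, MeOH) to 1-(3,4,5-trimethoxyphenyl)propan-1-ol F1 and dehydrated (TsOH, toluene, reflux) to (E)-isoelemicin F2. Bromide 2 is converted by Br/Li exchange, borylation and oxidation (n-BuLi; B(OMe)3; H2O2, NaOH) into 2-allyl-4,5-dimethoxyphenol F3, which PhI(OAc)2 in MeOH oxidises to 2-allyl-4,4,5-trimethoxycyclohexa-2,5-dien-1-one F4. A strong acid (TfOH or SnCl4, MeCN, −30 °C) ionises F4, and the cation should add F2 at the allyl-bearing carbon with ring closure by the dienone oxygen, giving the racemic dihydrobenzofuranone as a mixture of diastereomers. Racemic 12 F5 would be separated from them and resolved by preparative chromatography on a chiral phase to return to 12.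

2. Step 5 (Proposed new method). What may go wrong: oxidation of the trimethoxyphenyl ring or of the alkene competes; solvent instead of the benzoate captures the cation (loss of facial control); or the hemi-orthoester collapses to the tertiary benzoate and frees O1 too early. Fallback (known chemistry, sets out from 3, comes back at 8): the ring is carried as a free phenol so that the classical iodine(III) oxidation of p-alkylphenols to p-quinols applies. Commercial chavibetol (5-allyl-2-methoxyphenol) is brominated para to OH (NBS, MeCN) to 5-allyl-4-bromo-2-methoxyphenol F6 and silylated (TIPSCl, imidazole) to its TIPS ether F7. α-Arylation of 3 with F7, DKR hydrogenation and Mitsunobu benzoylation under the conditions of steps 2–4 should give ketone F8, (1S,2S)-alcohol F9 and (1R,2S)-benzoate F10. TBAF frees phenol F11, and PhI(OAc)2 in MeCN–H2O should oxidise it to the p-quinol, with water as the nucleophile if the benzoate does not take part, in which case the two ring-carbinol epimers are separated. The epimer with the S-configured ring carbinol is 8.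

3. Step 4. What may go wrong: E2 elimination of the activated alcohol to the trisubstituted stilbene and partial SN1 loss of configuration at the benzylic carbon. Fallback (known chemistry, sets out from 4, comes back at 6): Corey–Bakshi–Shibata reduction of racemic 4 (the Me-CBS enantiomer chosen for the 1R carbinol, BH3·SMe2, THF, −20 °C) under catalyst control should give the (1R,2S)-alcohol F12 and the (1R,2R)-alcohol F13 from the two ketone enantiomers. They are separated, F13 can be re-oxidised to 4, and F12 is benzoylated with retention (BzCl, pyridine, DMAP) to 6.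

**Further compounds**
F1 | step 6 | 1-(3,4,5-trimethoxyphenyl)propan-1-ol (racemic) | CCC(O)c1cc(OC)c(OC)c(OC)c1
F2 | step 6 | (E)-isoelemicin, (E)-1,2,3-trimethoxy-5-(prop-1-en-1-yl)benzene | C/C=C/c1cc(OC)c(OC)c(OC)c1
F3 | step 6 | 2-allyl-4,5-dimethoxyphenol | C=CCc1cc(OC)c(OC)cc1O
F4 | step 6 | 2-allyl-4,4,5-trimethoxycyclohexa-2,5-dien-1-one | C=CCC1=CC(OC)(OC)C(OC)=CC1=O
F5 | step 6 | racemic 12 (relative configuration as drawn) | C=CC[C@]12C=C(OC)C(=O)C=C1O[C@@H](c1cc(OC)c(OC)c(OC)c1)[C@H]2C
F6 | step 5 | 5-allyl-4-bromo-2-methoxyphenol | C=CCc1cc(O)c(OC)cc1Br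
F7 | step 5 | (5-allyl-4-bromo-2-methoxyphenoxy)triisopropylsilane | C=CCc1cc(O[Si](C(C)C)(C(C)C)C(C)C)c(OC)cc1Br
F8 | step 5 | rac-2-[2-allyl-5-methoxy-4-(triisopropylsilyloxy)phenyl]-1-(3,4,5-trimethoxyphenyl)propan-1-one | CC(C(=O)c1cc(OC)c(OC)c(OC)c1)c1cc(OC)c(O[Si](C(C)C)(C(C)C)C(C)C)cc1CC=C
F9 | step 5 | (1S,2S)-2-[2-allyl-5-methoxy-4-(triisopropylsilyloxy)phenyl]-1-(3,4,5-trimethoxyphenyl)propan-1-ol | C[C@@H](c1cc(OC)c(O[Si](C(C)C)(C(C)C)C(C)C)cc1CC=C)[C@H](O)c1cc(OC)c(OC)c(OC)c1
F10 | step 5 | (1R,2S)-2-[2-allyl-5-methoxy-4-(triisopropylsilyloxy)phenyl]-1-(3,4,5-trimethoxyphenyl)propyl benzoate | C[C@@H](c1cc(OC)c(O[Si](C(C)C)(C(C)C)C(C)C)cc1CC=C)[C@@H](OC(=O)c1ccccc1)c1cc(OC)c(OC)c(OC)c1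
F11 | step 5 | (1R,2S)-2-(2-allyl-4-hydroxy-5-methoxyphenyl)-1-(3,4,5-trimethoxyphenyl)propyl benzoate | C[C@@H](c1cc(OC)c(O)cc1CC=C)[C@@H](OC(=O)c1ccccc1)c1cc(OC)c(OC)c(OC)c1
F12 | step 4 | (1R,2S)-2-(2-allyl-4,5-dimethoxyphenyl)-1-(3,4,5-trimethoxyphenyl)propan-1-ol | C[C@@H](c1cc(OC)c(OC)cc1CC=C)[C@@H](O)c1cc(OC)c(OC)c(OC)c1
F13 | step 4 | (1R,2R)-2-(2-allyl-4,5-dimethoxyphenyl)-1-(3,4,5-trimethoxyphenyl)propan-1-ol | C[C@H](c1cc(OC)c(OC)cc1CC=C)[C@@H](O)c1cc(OC)c(OC)c(OC)c1
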